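Compound numbers are those of the compound list after the steps; 16 is the target. Ring atoms carry the quinone numbering (C1 and C4 carbonyl, C2 hydroxyl, C3 chain, C5 methoxyl, C6 H), and the chain is numbered C1' outward from C3.

## Analysis of the target

Irisoquin C (16) is 2-hydroxy-5-methoxy-3-nonadecyl-1,4-benzoquinone: one six-membered carbocycle with carbonyls at C1 and C4, a free enolic hydroxyl at C2, an unbranched saturated C19 chain at C3, a methoxyl at C5 and the only ring hydrogen at C6. There is no stereocentre and no alkene geometry to control, so the whole problem is regiochemical, on a ring substituted at five of six carbons. The oxygens on C2 and C5 occupy near-equivalent vinylogous-acid positions and differ only in that O2 is free and flanked by the chain, whereas O5 is methylated and flanked by hydrogen; telling them apart late, on a dihydroxyquinone, is unattractive. The hydroxyquinone is redox-active, acidic and base-sensitive, and the C5 methoxyl is a vinylogous ester open to addition–elimination, so the quinone should appear only in the last operation. The chain is odd-numbered, which favours assembly from an even-numbered fatty building block, and it makes all late intermediates waxy and hard to separate from close isomers. The plan rests on the ortho relation between the free hydroxyl on C2 and the chain on C3: with a C2'=C3' double bond this is an ortho-allylphenol, the product pattern of an aromatic Claisen rearrangement in which the whole chain starts on O2 and the bond-forming step itself sets O2 free.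

## Retrosynthetic reasoning

**16 to 14.** The quinone 16 is first taken back to its reduced form, the benzene-1,2,4-triol 15. No skeletal bond is cut. The free hydroxyls of 15 sit on C1, C2 and C4, and C1/C4 is their only para pair, so oxidation can give only one para-quinone. Triol 15 is in turn the product of exhaustive hydrogenation of 14, in which O1 and O4 are benzyl ethers, O2 is free and the chain holds a C2'=C3' alkene. Benzyl is chosen because one hydrogenation saturates the alkene and frees both oxygens. The C5 methyl ether is then the only permanent O-alkyl group, and no selective demethylation is ever needed.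

**14 to 12.** In 14 the C3–C1' bond is cut and the chain is returned to O2, giving the secondary allylic aryl ether 12 (forward, through dienone 13). The cut is made here because C3 lies between two oxygen-bearing carbons on an electron-rich ring. An intermolecular alkylation at that site would compete with O-alkylation and with attack at C6, whereas the sigmatropic shift delivers the chain intramolecularly to the carbon next to the carrier oxygen. The step gains the one skeletal bond that joins ring and chain, and it also differentiates the oxygens, since only the carrier oxygen O2 ends up free. The forward reaction must direct the chain to C3 alone, which holds because the other ortho carbon (C1) bears benzyloxy and the para carbon (C5) bears methoxyl.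

**12 to 7 and 11.** The O2–C3' bond of 12 is cut to phenol 7 and the racemic allylic alcohol 11. The ether has to be the branched, secondary one. The [3,3] shift transposes the allyl unit, so an ether bound through the chain terminus would deliver a chain branched at C1'. The forward reaction must therefore form a hindered secondary alkyl aryl ether without allylic transposition. The configuration at the carbinol carbon is irrelevant because that carbon becomes sp2 in the rearrangement.

**11 to 8 and 9.** Alcohol 11 is cut between C3' and C4' into the Grignard reagent 10, made from 1-bromohexadecane 8, and acrolein 9. This divides the odd C19 chain into a cheap even C16 halide and a C3 enal, and 1,2-addition gives the allylic alcohol directly.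

**7 to 1 and 2.** The hydroxyl of 7 is traced to a formyl group: aldehyde 5 gives formate 6 by aryl migration to a peroxide oxygen, and 6 gives 7 by solvolysis. Aldehyde 5 comes from arene 3 by electrophilic formylation through iminium salt 4. The position attacked is para to the methoxyl and ortho to one benzyloxy group, the only site activated by two oxygens without being flanked on both sides. Arene 3 is the double benzyl ether of methoxyhydroquinone 1, made with two equivalents of benzyl bromide 2, one for each phenolic oxygen. Compound 1 already holds the C5 methoxyl and the O1/O4 pair in the right relation, so the ring is bought rather than built.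

## Alternatives that were turned down

**Alternative 1:** The ring bonds C3–C4 and C5–C6 are cut. C4 and C5 then come from diethyl oxalate A2, and C6, C1, C2 and C3 with the chain come from tricosane-2,3-dione A1.
- Forward key step: an alkoxide-mediated double Claisen condensation, in which the methyl carbon and the chain-bearing methylene of A1 each acylate one ester carbonyl of A2. This closes the ring and, after enolisation, gives 2,5-dihydroxy-3-nonadecyl-1,4-benzoquinone A3. A mono-O-methylation at O5 would finish the synthesis.
- For: the ring is made de novo in one step without protecting groups. Counted from A1 this is clearly shorter than the chosen route, and that point is conceded.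
- Against: A1 is an unsymmetrical long-chain 1,2-diketone that needs its own synthesis, which uses up much of the saving. Enolisable α-diketones self-condense under alkoxide, and the ring-closing acylation must occur at the more hindered, less acidic methylene. Most seriously, the hydroxyls on C2 and C5 of A3 exchange roles by tautomerism, so the methylation must distinguish them by the steric shadow of the chain alone. Wrongly or doubly methylated material would be a waxy isomer of the target.
- Comparison: the chosen route is longer, but each oxygen has its identity from the outset. The methyl comes with 1, the free hydroxyl is the Claisen carrier oxygen, and the carbonyl oxygens are the benzyl ethers.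

**Alternative 2:** The C4–C5 ring bond is cut and the six-membered ring is traced to a four-membered one, 3-tert-butoxy-4-hydroxy-4-[(Z)-2-methoxyethenyl]-2-nonadecylcyclobut-2-en-1-one A4. This would be built from a squaric diester by adding a C19 alkyl-metal reagent and then (Z)-(2-methoxyethenyl)lithium A5.
- Forward key step: heating A4 opens the cyclobutenone to a dienylketene, and 6π-electrocyclisation joins the ketene carbon (C4) to the methoxy-bearing vinyl carbon (C5). Tautomerisation gives 2-tert-butoxy-5-methoxy-3-nonadecylbenzene-1,4-diol A6. Oxidation and acid removal of the tert-butyl group would follow.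
- For: every substituent position follows from the order of the two additions, and the second addition is directed electronically to the carbonyl next to the alkoxy-bearing carbon. Regiochemical security is equal to that of the chosen route and the step count is comparable or slightly lower.
- Against: the intact odd-numbered C19 chain is needed as an organometallic reagent. A5 is prone to β-elimination of methoxide. The tertiary cyclobutenol A4 is sensitive. The tert-butyl enol ether must survive the thermolysis and then be cleaved by acid from a methoxyquinone.
- Comparison: this route builds the ring more elegantly. The chosen route offers classical, robust steps on cheap materials and makes the C19 chain from C16 plus C3.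

**Alternative 3:** The chain bond C2'–C3' is cut, dividing the skeleton into an arylethyl fragment and a C17 alkyl fragment. Both are introduced as carboxylic acids activated as the redox-active esters 1,3-dioxoisoindolin-2-yl 3-(3,5-dimethoxyphenyl)propanoate A7 and 1,3-dioxoisoindolin-2-yl octadecanoate A8.
- Forward key step: cathodic reduction with a NiCl2-derived catalyst couples A7 and A8 with loss of two CO2 to give 1,3-dimethoxy-5-nonadecylbenzene A9.
- For: the odd chain comes from the most abundant even fatty acid without organometallic reagents. On chain construction alone this is at least as good as the Grignard addition of the chosen route.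
- Against: both partners give unstabilised primary alkyl radicals that the catalyst cannot tell apart, so homo-coupling competes statistically unless one ester is used in excess. More decisively, A9 has oxygen only at the two positions meta to the chain. The target also needs oxygen at both ortho positions and a quinone oxidation level. The two methoxyls of A9 are equivalent although only one may remain. The most nucleophilic and most acidic C–H of A9, between the methoxyls, is the one that must stay C–H as C6.
- Comparison: this key step solves the easy part and leaves a long, regiochemically delicate oxidation sequence. In the chosen route the Claisen step forms the ring–chain bond and fixes the oxygen pattern in the same event.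

Key step: step 6

Assumption: alcohol 11, ether 12 and dienone 13 are racemic; the target has no stereocentre, so no enantiocontrol is needed.

## Route

Step 1
Reactants: 1 methoxyhydroquinone (2-methoxybenzene-1,4-diol); 2 benzyl bromide
Product: 3 1,4-bis(benzyloxy)-2-methoxybenzene
Conditions: BnBr (2.2 equiv), K2CO3 (3 equiv), DMF, 60 °C, N2 (degassed)
Reagents that add atoms: benzyl bromide BrCc1ccccc1 (the second equivalent of 2; one benzyl group goes to each phenolic oxygen)
Why: Double Williamson ether synthesis; both phenoxides are unhindered and benzyl bromide is a reactive SN2 electrophile, so two equivalents should cap both oxygens, while exclusion of air keeps the electron-rich hydroquinone anions from oxidising to the quinone.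

Step 2
Reactants: 3 1,4-bis(benzyloxy)-2-methoxybenzene
Product: 5 2,5-bis(benzyloxy)-4-methoxybenzaldehyde, via iminium chloride 4 (not isolated)
Conditions: POCl3, DMF, 0 → 75 °C; then H2O, 0 °C → rt
Reagents that add atoms: N,N-dimethylformamide CN(C)C=O (formyl carbon); water O (carbonyl oxygen)
Why: Vilsmeier–Haack formylation; 1,2,4-trialkoxybenzenes are attacked para to the 2-alkoxy group and ortho to the 4-alkoxy group, the only site activated by two oxygens that is not flanked on both sides, and the mild chloroiminium electrophile should leave the benzyl ethers intact.

Step 3
Reactants: 5 2,5-bis(benzyloxy)-4-methoxybenzaldehyde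
Product: 7 2,5-bis(benzyloxy)-4-methoxyphenol, via aryl formate 6 (not isolated)
Conditions: mCPBA, CH2Cl2, 0 °C → rt; aq Na2S2O3/NaHCO3 wash; then K2CO3 (cat.), MeOH, rt, N2
Reagents that add atoms: 3-chloroperbenzoic acid (mCPBA) O=C(OO)c1cccc(Cl)c1
Why: Baeyer–Villiger oxidation of the Dakin type; in the Criegee adduct the electron-rich aryl group migrates in preference to hydrogen to give the formate, which mild methanolysis cleaves to the phenol after the excess peracid has been destroyed.

Step 4
Reactants: 8 1-bromohexadecane; 9 acrolein
Product: 11 rac-nonadec-1-en-3-ol, via hexadecylmagnesium bromide 10 (not isolated)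
Conditions: Mg, I2 (cat.), THF, 50 °C; then 9, THF, −78 → 0 °C; aq NH4Cl
Reagents that add atoms: none
Why: Grignard formation followed by 1,2-addition to an enal; alkylmagnesium halides attack the carbonyl of acrolein rather than the β-carbon at low temperature, and the carbinol centre is formed racemic, which is all that is required.

Step 5
Reactants: 7 2,5-bis(benzyloxy)-4-methoxyphenol; 11 rac-nonadec-1-en-3-ol
Product: 12 rac-1,4-bis(benzyloxy)-2-methoxy-5-(nonadec-1-en-3-yloxy)benzene
Conditions: PPh3, DIAD, THF, 0 °C → rt
Reagents that add atoms: none
Why: Mitsunobu etherification; the phenol protonates the betaine and its phenoxide displaces the alkoxyphosphonium group at the carbinol carbon with inversion, giving the branched ether directly; the stereocentre remains racemic and is consumed in step 6.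

Step 6
Reactants: 12 rac-1,4-bis(benzyloxy)-2-methoxy-5-(nonadec-1-en-3-yloxy)benzene
Product: 14 3,6-bis(benzyloxy)-4-methoxy-2-[(E)-nonadec-2-en-1-yl]phenol, via ortho-dienone 13 (not isolated)
Conditions: PhNEt2, 190 °C, Ar (degassed), sealed tube
Reagents that add atoms: none
Why: Aromatic Claisen rearrangement: a concerted suprafacial [3,3]-sigmatropic shift through a chair-like six-membered transition state breaks the O2–C3' bond of 12 and joins the terminal alkene carbon (C1') to the one unsubstituted ortho carbon (C3), giving dienone 13, which enolises irreversibly to phenol 14. The closest known reaction type is the thermal ortho-Claisen rearrangement of α-alkyl-substituted allyl aryl ethers of polyalkoxyphenols. No ring is closed, because the cyclic array exists only in the transition state, and no lasting stereocentre is made: the sp3 centre of 13 is lost on tautomerisation and the C3' centre of 12 becomes an alkene carbon. The step needs site selectivity, and the substrate secures it: the other ortho carbon carries benzyloxy and the para carbon methoxyl, so shifts to those positions give non-enolisable dienones that can only revert, and the material should drain through the C–H position. The hexadecyl group prefers the equatorial position of the chair, which should favour the E alkene, and the geometry is immaterial because step 7 saturates it. The α-alkyl group weakens the breaking C–O bond and should lower the barrier relative to a plain allyl ether, while the basic amine solvent suppresses acid-catalysed ionisation of the secondary ether and cyclisation of 14 onto its alkene. Benzyl aryl ethers and the methyl ether are expected to be inert at this temperature under argon.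

Step 7
Reactants: 14 3,6-bis(benzyloxy)-4-methoxy-2-[(E)-nonadec-2-en-1-yl]phenol
Product: 16 irisoquin C (2-hydroxy-5-methoxy-3-nonadecylcyclohexa-2,5-diene-1,4-dione), via triol 15 (not isolated)
Conditions: H2 (1 atm), 10% Pd/C, EtOAc–EtOH, rt; N2 purge, filter; then air, rt
Reagents that add atoms: none
Why: Catalytic hydrogenation saturates the disubstituted alkene and hydrogenolyses both benzyl aryl ethers in one operation; the electron-rich benzene-1,2,4-triol is then autoxidised by O2 to the hydroxy-para-quinone, the only para-quinone its three hydroxyls allow and the more stable tautomer relative to the ortho-quinone.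

## Compound list

1 | methoxyhydroquinone (2-methoxybenzene-1,4-diol) | COc1cc(O)ccc1O | starting material
2 | benzyl bromide | BrCc1ccccc1 | starting material
3 | 1,4-bis(benzyloxy)-2-methoxybenzene | COc1cc(OCc2ccccc2)ccc1OCc1ccccc1 | intermediate
4 | N-[2,5-bis(benzyloxy)-4-methoxybenzylidene]-N-methylmethanaminium chloride | COc1cc(OCc2ccccc2)c(C=[N+](C)C)cc1OCc1ccccc1.[Cl-] | intermediate (not isolated)
5 | 2,5-bis(benzyloxy)-4-methoxybenzaldehyde | COc1cc(OCc2ccccc2)c(C=O)cc1OCc1ccccc1 | intermediate
6 | 2,5-bis(benzyloxy)-4-methoxyphenyl formate | COc1cc(OCc2ccccc2)c(OC=O)cc1OCc1ccccc1 | intermediate (not isolated)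
7 | 2,5-bis(benzyloxy)-4-methoxyphenol | COc1cc(OCc2ccccc2)c(O)cc1OCc1ccccc1 | intermediate
8 | 1-bromohexadecane | CCCCCCCCCCCCCCCCBr | starting material
9 | acrolein (prop-2-enal) | C=CC=O | starting material
10 | hexadecylmagnesium bromide | CCCCCCCCCCCCCCCC[Mg]Br | intermediate (not isolated)
11 | rac-nonadec-1-en-3-ol | CCCCCCCCCCCCCCCCC(O)C=C | intermediate
12 | rac-1,4-bis(benzyloxy)-2-methoxy-5-(nonadec-1-en-3-yloxy)benzene | CCCCCCCCCCCCCCCCC(C=C)Oc1cc(OCc2ccccc2)c(OC)cc1OCc1ccccc1 | intermediate
13 | rac-2,5-bis(benzyloxy)-4-methoxy-6-[(E)-nonadec-2-en-1-yl]cyclohexa-2,4-dien-1-one | O=C1C(C/C=C/CCCCCCCCCCCCCCCC)C(OCc2ccccc2)=C(OC)C=C1OCc1ccccc1 | intermediate (not isolated)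
14 | 3,6-bis(benzyloxy)-4-methoxy-2-[(E)-nonadec-2-en-1-yl]phenol | CCCCCCCCCCCCCCCC/C=C/Cc1c(O)c(OCc2ccccc2)cc(OC)c1OCc1ccccc1 | intermediate
15 | 5-methoxy-3-nonadecylbenzene-1,2,4-triol | CCCCCCCCCCCCCCCCCCCc1c(O)c(O)cc(OC)c1O | intermediate (not isolated)
16 | irisoquin C (2-hydroxy-5-methoxy-3-nonadecylcyclohexa-2,5-diene-1,4-dione) | CCCCCCCCCCCCCCCCCCCC1=C(O)C(=O)C=C(OC)C1=O | target

## Step count and risk

Total step count: 7. Longest linear sequence: 6 steps (1, 2, 3, 5, 6, 7); step 4 is a one-step side branch that joins at step 5.

**Step 6 (key step).** The most likely failure is fragmentation of the secondary allylic C–O bond outrunning the concerted shift. Thermal ionisation or elimination towards a conjugated diene would return phenol 7, because the ether is both secondary-allylic and attached to a good phenoxide leaving group. A second risk is acid-promoted cyclisation of the product phenol onto its alkene. The fallback delivers the chain in two pieces. It sets out from phenol 7, and O-allylation (allyl bromide, K2CO3, acetone, reflux) should give 1,4-bis(benzyloxy)-2-methoxy-5-(prop-2-en-1-yloxy)benzene F1. This primary ether has neither a secondary C–O bond nor β-hydrogens, and plain ortho-Claisen rearrangement (PhNEt2, 200 °C) should give 3,6-bis(benzyloxy)-4-methoxy-2-(prop-2-en-1-yl)phenol F2. Olefin cross-metathesis of F2 with excess octadec-1-ene (second-generation Grubbs catalyst (H2IMes)(PCy3)Cl2Ru=CHPh, CH2Cl2, 40 °C) would extend the allyl group by sixteen carbons and rejoin the route at 14, expected mainly as the E isomer; the geometry is erased in step 7.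

**Step 5.** The activated secondary allylic alcohol may be attacked at the alkene terminus (allylic transposition to the linear ether) or may eliminate. Conversion may also stall, because the phenol is electron-rich, only weakly acidic and hindered by the ortho benzyloxy group. The fallback builds the branched ether by SN2 chemistry and makes the vinyl group afterwards. It sets out from phenol 7, and alkylation with methyl 2-bromooctadecanoate (K2CO3, DMF, 60 °C) should give methyl 2-[2,5-bis(benzyloxy)-4-methoxyphenoxy]octadecanoate F3. Partial reduction (i-Bu2AlH, toluene, −78 °C) should give 2-[2,5-bis(benzyloxy)-4-methoxyphenoxy]octadecanal F4. Wittig methylenation (Ph3PCH3Br, KOt-Bu, THF, 0 °C) would rejoin the route at 12.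

**Step 7.** Hydrogenation and debenzylation are routine; the doubt lies in the autoxidation. The free triol may couple oxidatively, or be degraded by the hydrogen peroxide that forms, before clean conversion to the quinone. The waxy product also leaves little room for purification. The fallback isolates a stable derivative first. It sets out from 14: hydrogenation as in step 7, then trapping of 15 under N2 with Ac2O/pyridine, should give 5-methoxy-3-nonadecylbenzene-1,2,4-triyl triacetate F5, which can be purified. Methanolysis open to air (NaOMe, MeOH, rt, then dilute acid) would release and oxidise the triol and arrive at 16. Methanol makes any alkoxide exchange at C5 degenerate.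

**Step 2.** Formylation of the moderately activated ring needs heat. Under those conditions hydrogen chloride may cleave a benzyl ether, and some attack at the other open positions may lower regiocontrol. The fallback introduces the oxygen through a halide instead of a formyl group. It sets out from 3, and low-temperature bromination (NBS, MeCN, 0 °C), which is kinetically more selective, should give 1,4-bis(benzyloxy)-2-bromo-5-methoxybenzene F6. Bromine–lithium exchange (n-BuLi, THF, −78 °C) should give [2,5-bis(benzyloxy)-4-methoxyphenyl]lithium F7, and B(OMe)3 should convert it to dimethyl [2,5-bis(benzyloxy)-4-methoxyphenyl]boronate F8. Oxidation (H2O2, aq NaOH, 0 °C) would rejoin the route at phenol 7, bypassing 5 and 6.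

## Further compounds

F1 | step 6 | 1,4-bis(benzyloxy)-2-methoxy-5-(prop-2-en-1-yloxy)benzene | C=CCOc1cc(OCc2ccccc2)c(OC)cc1OCc1ccccc1
F2 | step 6 | 3,6-bis(benzyloxy)-4-methoxy-2-(prop-2-en-1-yl)phenol | C=CCc1c(O)c(OCc2ccccc2)cc(OC)c1OCc1ccccc1
F3 | step 5 | rac-methyl 2-[2,5-bis(benzyloxy)-4-methoxyphenoxy]octadecanoate | CCCCCCCCCCCCCCCCC(Oc1cc(OCc2ccccc2)c(OC)cc1OCc1ccccc1)C(=O)OC
F4 | step 5 | rac-2-[2,5-bis(benzyloxy)-4-methoxyphenoxy]octadecanal | CCCCCCCCCCCCCCCCC(Oc1cc(OCc2ccccc2)c(OC)cc1OCc1ccccc1)C=O
F5 | step 7 | 5-methoxy-3-nonadecylbenzene-1,2,4-triyl triacetate | CCCCCCCCCCCCCCCCCCCc1c(OC(C)=O)c(OC(C)=O)cc(OC)c1OC(C)=O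
F6 | step 2 | 1,4-bis(benzyloxy)-2-bromo-5-methoxybenzene | COc1cc(OCc2ccccc2)c(Br)cc1OCc1ccccc1
F7 | step 2 | [2,5-bis(benzyloxy)-4-methoxyphenyl]lithium | COc1cc(OCc2ccccc2)c([Li])cc1OCc1ccccc1
F8 | step 2 | dimethyl [2,5-bis(benzyloxy)-4-methoxyphenyl]boronate | COc1cc(OCc2ccccc2)c(B(OC)OC)cc1OCc1ccccc1
A1 | alternative 1 | tricosane-2,3-dione | CC(=O)C(=O)CCCCCCCCCCCCCCCCCCCC
A2 | alternative 1 | diethyl oxalate | CCOC(=O)C(=O)OCC
A3 | alternative 1 | 2,5-dihydroxy-3-nonadecylcyclohexa-2,5-diene-1,4-dione | CCCCCCCCCCCCCCCCCCCC1=C(O)C(=O)C=C(O)C1=O
A4 | alternative 2 | rac-3-tert-butoxy-4-hydroxy-4-[(Z)-2-methoxyethenyl]-2-nonadecylcyclobut-2-en-1-one | CCCCCCCCCCCCCCCCCCCC1=C(OC(C)(C)C)C(O)(/C=C\OC)C1=O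
A5 | alternative 2 | (Z)-(2-methoxyethenyl)lithium | [Li]/C=C\OC
A6 | alternative 2 | 2-tert-butoxy-5-methoxy-3-nonadecylbenzene-1,4-diol | CCCCCCCCCCCCCCCCCCCc1c(O)c(OC)cc(O)c1OC(C)(C)C
A7 | alternative 3 | 1,3-dioxoisoindolin-2-yl 3-(3,5-dimethoxyphenyl)propanoate | COc1cc(CCC(=O)ON2C(=O)c3ccccc3C2=O)cc(OC)c1
A8 | alternative 3 | 1,3-dioxoisoindolin-2-yl octadecanoate | CCCCCCCCCCCCCCCCCC(=O)ON1C(=O)c2ccccc2C1=O
A9 | alternative 3 | 1,3-dimethoxy-5-nonadecylbenzene | CCCCCCCCCCCCCCCCCCCc1cc(OC)cc(OC)c1
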